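If living ends die at a steady pace while something else eats their monomer, I ask how much monomer the ends can reach before they are gone.

| flask | free monomer | transfer agent | protic impurity | initiator | stray impurity | time |
|---|---|---|---|---|---|---|
| red | 46 mM | 4.60 mM | 23.0 mM | 1.1 mM | 0.45 mM | 12 h |
| green | 46 mM | 2.50 mM | 23.0 mM | 1.1 mM | 0.45 mM | 12 h |

    initiator + stray impurity → spent initiator (k1 = 26000 M⁻¹ min⁻¹)
    protic impurity + free monomer → quenched substrate (k2 = 0.22 M⁻¹ min⁻¹)
    living end + transfer agent → dead chain (k3 = 4.3 M⁻¹ min⁻¹)
    free monomer + initiator → living end + monomer in chains (k4 = 23 M⁻¹ min⁻¹)
    free monomer + living end → monomer in chains + living end, rate k5*[living end]*[free monomer] (k5 = 13 M⁻¹ min⁻¹)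

- the average divides the monomer in chains by the number of chains begun, living and dead together
- run time (red): 12 h

* which of the two ends with the longer chains by the average number of monomer units in a chain (chains begun, living or dead) ("neither" if they lie within 10%) (red / green / neither)
* average number of monomer units in a chain (chains begun, living or dead) at the end, red
* average number of monomer units in a chain (chains begun, living or dead) at the end, green

I began with the chains. The stray impurity falls at 28.6 min⁻¹ against the charged initiator, far faster than the initiator goes to free monomer at 1.06 min⁻¹. So the impurity takes its 0.45 mM first and leaves 0.650 mM of chains begun in both flasks. With growth as the main step, those chains hold at most 70.8 units each if they take up the charged monomer.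

Then I added death. Transfer agent removes ends at a pseudo-first-order pace, 0.0198 min⁻¹ in red and 0.0107 min⁻¹ in green. With ends decaying this way, the growth they can still do sums to the growth constant times the chains begun over the death pace, so by this reckoning [free monomer] levels off at a plateau, 65.2% of the charge in red, and the length comes down to 24.6 units in red and 38.5 in green.

Last came the protic impurity, which eats free monomer at 0.00506 min⁻¹ at its charge, slower than red's ends die but still a rival. So I defined the reach as the growth constant times the chains begun, divided by the sum of the ends' death pace and the monomer's quenching pace, and the share of monomer entering chains as one minus the exponential of minus the reach. The reach is 0.340 in red and 0.534 in green, which gives 20.4 and 29.3 units. In red the impurity's half-life of 1.1 h is not far above the 0.58 h of an end, so [protic impurity] sags during growth and the charged pace overstates the quenching. I therefore took the lengths with and without quenching as brackets. Green's low end still beat red's high end by more than the margin.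

The forecast gave 22.4 (range 20.5 to 24.5) for red and 32.8 (30 to 36) for green, saying “Green grows longer chains because its lower transfer-agent level keeps ends alive longer”. My brackets held both numbers but named no single value.

The simulation gave 22.6 in red and 33.0 in green, so green ended longer.

In red, growth reached its midpoint at 0.473 h and quenching at 1.52 h, later than growth. Red's monomer in chains stood at 31.9% of the charge, between the reach's 28.8% and the 34.8% reckoned without quenching. In the flask like red but with 57 mM of protic impurity, the reach falls to 0.261, which gives a low end of 16.3 units, and that flask ended at 18.1.

The numbers of this flask are those of an exercise.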